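**Plan**

1. Ring A is a pyrrole with CH2OH on C2, CH2CO2H on C3, CH2CH2CO2H on C4 and the bridge CH2 on C5. Cutting C3–C4 and N–C5 unfolds it into two enamine arms, N–C2=C3 and N–C5=C4, on the two nitrogens of a hydrazine. This 3,4-diaza-1,5-diene is the feature that lets a [3,3] shift make C3–C4.
2. The N,N'-di-Boc dialkenylhydrazine is cut at both N–C(sp2) bonds into BocNHNHBoc, an iodoalkene (silyloxymethyl and acetate carbons) and a bromoalkene (propionate chain plus the ring B–C–D tripyrrane).
3. The tripyrrane is cut at its two CH2 bridges and at the ring B CH2–C(Br) bond, so one Knorr pyrrole supplies rings B, C and D.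
4. Forward: Knorr pyrrole; ring B joined to the bromoalkene (Negishi); rings C then D added by acid-catalysed pyrromethane couplings; N-Boc protection; two Cu-catalysed N-alkenylations; ring A closed last; desilylation and hydroxide deprotection.
5. The target has no stereocentre. The alkene geometries (Z from the Negishi coupling, E from the radical addition) only feed the rearrangement and vanish when ring A aromatises.

Key step: step 15

Assumption: the final acid cyclises or oligomerises below about pH 11, so it would be produced and kept as its octapotassium salt in the alkaline hydrolysate; the neutral octa-acid is the formal product.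
Assumption: the iodoalkene of step 13 is drawn as the E isomer expected to predominate; any Z isomer would pass through the same steps to the same pyrrole.

**Route**

Step 1
Reactants: 1 Meldrum's acid (2,2-dimethyl-1,3-dioxane-4,6-dione); 2 methyl 4-chloro-4-oxobutanoate
Product: 4 1-tert-butyl 6-methyl 3-oxohexanedioate, via acyl Meldrum's acid 3 (not isolated)
Conditions: pyridine, CH2Cl2, 0 °C to rt; then t-BuOH, toluene, 90 °C
Reagents that add atoms: tert-butanol, CC(C)(C)O
Why: C-acylation of Meldrum's acid followed by alcoholysis with loss of acetone and CO2 (Meldrum's acid route to β-keto esters) is a standard one-flask preparation and leaves the methyl ester untouched.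

Step 2
Reactants: 4 1-tert-butyl 6-methyl 3-oxohexanedioate; 5 pentane-2,4-dione
Product: 8 tert-butyl 4-acetyl-3-(3-methoxy-3-oxopropyl)-5-methyl-1H-pyrrole-2-carboxylate, via oxime 6 (not isolated), via amino ketone 7 (not isolated)
Conditions: NaNO2, AcOH/H2O, 5–10 °C; then 5, Zn dust, NaOAc, AcOH, 65–75 °C
Reagents that add atoms: sodium nitrite, [Na+].[O-]N=O
Why: Knorr pyrrole synthesis: nitrosation occurs at the doubly activated C2 methylene, zinc reduces the oxime to the α-amino ketone in the presence of the diketone, and condensation should place CO2t-Bu on C2, the propionate chain on C3, acetyl on C4 and methyl on C5.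

Step 3
Reactants: 8 tert-butyl 4-acetyl-3-(3-methoxy-3-oxopropyl)-5-methyl-1H-pyrrole-2-carboxylate
Product: 9 tert-butyl 4-(2-methoxy-2-oxoethyl)-3-(3-methoxy-3-oxopropyl)-5-methyl-1H-pyrrole-2-carboxylate
Conditions: Tl(NO3)3·3H2O, MeOH, rt, short reaction time
Reagents that add atoms: methanol, CO
Why: Oxidative rearrangement of an aryl methyl ketone to the methyl arylacetate with thallium trinitrate in methanol (oxythallation, then 1,2-shift of the electron-rich pyrrolyl group) is the classical way to turn a 4-acetylpyrrole ester into the pyrrole acetic ester.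

Step 4
Reactants: 9 tert-butyl 4-(2-methoxy-2-oxoethyl)-3-(3-methoxy-3-oxopropyl)-5-methyl-1H-pyrrole-2-carboxylate
Product: 10 tert-butyl 5-(acetoxymethyl)-4-(2-methoxy-2-oxoethyl)-3-(3-methoxy-3-oxopropyl)-1H-pyrrole-2-carboxylate
Conditions: Pb(OAc)4, AcOH, rt
Reagents that add atoms: lead tetraacetate, CC(=O)O[Pb](OC(C)=O)(OC(C)=O)OC(C)=O
Why: Lead tetraacetate side-chain acetoxylation of an α-methylpyrrole-2-carboxylate proceeds through the azafulvene and is selective for the α-methyl group, giving the pyrrolylmethyl electrophile used twice later.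

Step 5
Reactants: 9 tert-butyl 4-(2-methoxy-2-oxoethyl)-3-(3-methoxy-3-oxopropyl)-5-methyl-1H-pyrrole-2-carboxylate
Product: 11 di-tert-butyl 4-(2-methoxy-2-oxoethyl)-3-(3-methoxy-3-oxopropyl)-5-methyl-1H-pyrrole-1,2-dicarboxylate
Conditions: Boc2O, DMAP (cat.), MeCN, rt
Reagents that add atoms: di-tert-butyl dicarbonate, CC(C)(C)OC(=O)OC(=O)OC(C)(C)C
Why: DMAP-catalysed N-acylation (Boc protection) of the acidic N–H of a pyrrole-2-ester makes the ring electron-poor, so that a halomethyl group and an organozinc can be carried on it without azafulvene formation.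

Step 6
Reactants: 11 di-tert-butyl 4-(2-methoxy-2-oxoethyl)-3-(3-methoxy-3-oxopropyl)-5-methyl-1H-pyrrole-1,2-dicarboxylate
Product: 12 di-tert-butyl 5-(bromomethyl)-4-(2-methoxy-2-oxoethyl)-3-(3-methoxy-3-oxopropyl)-1H-pyrrole-1,2-dicarboxylate
Conditions: NBS, AIBN (cat.), PhCF3, 80 °C
Reagents that add atoms: N-bromosuccinimide, O=C1CCC(=O)N1Br
Why: Wohl–Ziegler radical bromination should favour the ring methyl group, because the electrophilic bromine atom avoids the ester-deactivated CH2CO2Me hydrogens and the hindered propionate CH2, and the fully substituted ring cannot be brominated.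

Step 7
Reactants: 13 methyl 4-oxobutanoate; 14 carbon tetrabromide
Product: 15 methyl 5,5-dibromopent-4-enoate
Conditions: PPh3, CH2Cl2, 0 °C
Reagents that add atoms: none
Why: Ramirez dibromo-olefination (first stage of the Corey–Fuchs sequence) of an aliphatic aldehyde is routine and tolerates the ester.

Step 8
Reactants: 12 di-tert-butyl 5-(bromomethyl)-4-(2-methoxy-2-oxoethyl)-3-(3-methoxy-3-oxopropyl)-1H-pyrrole-1,2-dicarboxylate; 15 methyl 5,5-dibromopent-4-enoate
Product: 17 di-tert-butyl 5-[(2Z)-2-bromo-6-methoxy-6-oxohex-2-en-1-yl]-4-(2-methoxy-2-oxoethyl)-3-(3-methoxy-3-oxopropyl)-1H-pyrrole-1,2-dicarboxylate, via benzylic zinc bromide 16 (not isolated)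
Conditions: Zn dust, LiCl, THF, 0 °C to rt; then 15, PdCl2(DPEphos) (3 mol%; DPEphos = bis[2-(diphenylphosphino)phenyl] ether), THF, 0 °C to rt
Reagents that add atoms: none
Why: LiCl-assisted zinc insertion gives an ester-tolerant benzylic-type zinc reagent, and in the trans-selective Negishi mono-coupling the zerovalent palladium formed from PdCl2(DPEphos) inserts into the C–Br bond trans to the alkyl chain of the 1,1-dibromoalkene, so one bromine is replaced and the (Z)-bromoalkene keeps its C=C on the propionate side.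

Step 9
Reactants: 17 ring B bromoalkene (N-Boc, C2 tert-butyl ester); 10 tert-butyl 5-(acetoxymethyl)-4-(2-methoxy-2-oxoethyl)-3-(3-methoxy-3-oxopropyl)-1H-pyrrole-2-carboxylate
Product: 19 ring B–C dipyrromethane tert-butyl ester, via α-free ring B pyrrole 18 (not isolated)
Conditions: TFA, CH2Cl2, 0 °C to rt, evaporate; then 10, p-TsOH·H2O (cat.), CH2Cl2, rt, Ar, dark
Reagents that add atoms: none
Why: TFA removes both tert-butyl groups and the pyrrole-2-carboxylic acid decarboxylates, after which the electron-rich α-free pyrrole attacks, at its only open position, the azafulvenium ion from the acetoxymethylpyrrole (classical acid-catalysed pyrromethane synthesis), the C2 ester of the incoming ring preventing further reaction.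

Step 10
Reactants: 19 ring B–C dipyrromethane tert-butyl ester; 10 tert-butyl 5-(acetoxymethyl)-4-(2-methoxy-2-oxoethyl)-3-(3-methoxy-3-oxopropyl)-1H-pyrrole-2-carboxylate
Product: 21 ring B–C–D tripyrrane tert-butyl ester, via α-free dipyrromethane 20 (not isolated)
Conditions: TFA, CH2Cl2, 0 °C to rt, evaporate; then 10, p-TsOH·H2O (cat.), CH2Cl2, rt, Ar, dark
Reagents that add atoms: none
Why: The same deprotection–decarboxylation and acid-catalysed pyrromethane coupling, now at the freed α-position of ring C, extends the chain head to tail by ring D.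

Step 11
Reactants: 21 ring B–C–D tripyrrane tert-butyl ester
Product: 23 tri-N-Boc ring B–C–D tripyrrane (Z)-bromoalkene, via α-free tripyrrane 22 (not isolated)
Conditions: TFA, CH2Cl2, 0 °C to rt, evaporate, NaHCO3 wash; then Boc2O (excess), DMAP, MeCN, 40 °C
Reagents that add atoms: di-tert-butyl dicarbonate, CC(C)(C)OC(=O)OC(=O)OC(C)(C)C
Why: Acidolysis and decarboxylation free the α-position of ring D, and immediate DMAP-catalysed Boc protection of the three pyrrole N–H groups turns the oxidation- and acid-sensitive tripyrrane into a robust one whose nitrogens cannot compete in the copper-catalysed steps.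

Step 12
Reactants: 23 tri-N-Boc ring B–C–D tripyrrane (Z)-bromoalkene; 24 di-tert-butyl hydrazine-1,2-dicarboxylate
Product: 25 N-alkenyl di-Boc hydrazine carrying the tripyrrane
Conditions: 24 (excess), CuI (20 mol%), N,N'-dimethylethylenediamine (40 mol%), Cs2CO3, toluene, 90 °C
Reagents that add atoms: none
Why: Goldberg-type copper-catalysed N-alkenylation of a carbamate-type N–H with a vinyl halide goes with retention of alkene geometry, and the excess of the symmetrical hydrazide should hold the reaction at the mono-alkenyl stage.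

Step 13
Reactants: 26 methyl iodoacetate; 27 tert-butyldimethyl(prop-2-yn-1-yloxy)silane
Product: 28 methyl (3E)-5-[(tert-butyldimethylsilyl)oxy]-4-iodopent-3-enoate
Conditions: Et3B (cat.), trace air, benzene, rt
Reagents that add atoms: none
Why: Kharasch-type iodine atom-transfer radical addition: the electrophilic radical •CH2CO2Me adds to the terminal alkyne carbon and the vinyl radical takes iodine from the iodoacetate, which fixes iodine on the carbon bearing CH2OSi and the C=C toward the acetate carbon, mainly as the E isomer.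

Step 14
Reactants: 25 N-alkenyl di-Boc hydrazine carrying the tripyrrane; 28 methyl (3E)-5-[(tert-butyldimethylsilyl)oxy]-4-iodopent-3-enoate
Product: 29 N,N'-di-Boc-N,N'-dialkenylhydrazine (tripyrrane arm and silyloxymethyl arm)
Conditions: 28 (excess), CuI (30 mol%), N,N'-dimethylethylenediamine (60 mol%), Cs2CO3, toluene, 80 °C
Reagents that add atoms: none
Why: A second Goldberg-type copper-catalysed N-alkenylation at the remaining N–H, run with the more reactive vinyl iodide in excess and an insoluble carbonate base to limit double-bond migration in the β,γ-unsaturated ester, completes the 3,4-diaza-1,5-diene with retention of both alkene geometries.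

Step 15
Reactants: 29 N,N'-di-Boc-N,N'-dialkenylhydrazine (tripyrrane arm and silyloxymethyl arm)
Product: 32 tetra-N-Boc bilane silyl ether octamethyl ester, via bis(N-Boc imine) 30 (not isolated), via cyclic aminal 31 (not isolated)
Conditions: degassed o-xylene (dilute), 140 °C, sealed vessel, Ar, dark
Reagents that add atoms: none
Why: Heating the 3,4-diaza-1,5-diene breaks the weak N–N bond while the two vinylic CH carbons join in a concerted [3,3]-sigmatropic shift through a chair-like transition state, giving bis(N-Boc imine) 30 with the C3–C4 bond of ring A in place. The closest known chemistry is the Piloty–Robinson pyrrole synthesis in its N,N'-diacyl-N,N'-dialkenylhydrazine form, including the thermal conversion of di-Boc dialkenylhydrazines into N-Boc pyrroles. One imine tautomerises to the ene-carbamate, whose nitrogen adds to the other N-acyl imine carbon in a 5-exo-trig closure to aminal 31, and loss of tert-butyl carbamate aromatises ring A. No stereocentre survives, since the two sp3 carbons created in 30 become C3 and C4 of the pyrrole. The step needs regiocontrol only, and this is built in: each C=C of 29 runs from the nitrogen-bearing carbon to its side-chain carbon (fixed in steps 8 and 13 and untouched by neutral heating), so the acetate carbon must end on C3 next to the silyloxymethyl carbon and the propionate on C4 next to the bridge carbon. The N-Boc groups on rings B, C and D keep the tripyrrane inert to heat and adventitious acid during the rearrangement.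

Step 16
Reactants: 32 tetra-N-Boc bilane silyl ether octamethyl ester
Product: 33 tetra-N-Boc hydroxymethylbilane octamethyl ester
Conditions: Bu4NF, AcOH, THF, 0 °C
Reagents that add atoms: none
Why: Fluoride-mediated cleavage of the primary silyl ether, buffered with acetic acid so that no alkoxide forms that could attack the neighbouring N-Boc group or the esters, gives a hydroxymethylpyrrole stabilised against azafulvene formation by its N-acyl group.

Step 17
Reactants: 33 tetra-N-Boc hydroxymethylbilane octamethyl ester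
Product: 34 preuroporphyrinogen (hydroxymethylbilane), kept as the octapotassium salt
Conditions: 2 M aq. KOH/THF (degassed), rt to 40 °C, Ar, dark; solution held at pH > 12
Reagents that add atoms: potassium hydroxide, [K+].[OH-]
Why: Hydroxide saponifies the eight methyl esters and cleaves the four pyrrole carbamates (acyl transfer with a pyrrolide leaving group), and in a strongly alkaline, methanol-free medium any transient azafulvene from ring A should be captured by hydroxide to give back the product.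

**Compound list**

In the oligopyrroles, each of rings B, C and D carries CH2CO2Me next to the ring carbon bearing the CH2 that leads toward ring A, and CH2CH2CO2Me next to the ring carbon bonded to the CH2 coming from the next ring (H or CO2t-Bu in ring D).

1 | Meldrum's acid (2,2-dimethyl-1,3-dioxane-4,6-dione) | CC1(C)OC(=O)CC(=O)O1 | starting material
2 | methyl 4-chloro-4-oxobutanoate | COC(=O)CCC(Cl)=O | starting material
3 | methyl 4-(2,2-dimethyl-4,6-dioxo-1,3-dioxan-5-ylidene)-4-hydroxybutanoate (acyl Meldrum's acid, enol form) | COC(=O)CCC(O)=C1C(=O)OC(C)(C)OC1=O | intermediate (not isolated)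
4 | 1-tert-butyl 6-methyl 3-oxohexanedioate | COC(=O)CCC(=O)CC(=O)OC(C)(C)C | intermediate
5 | pentane-2,4-dione | CC(=O)CC(C)=O | starting material
6 | 1-tert-butyl 6-methyl 2-(hydroxyimino)-3-oxohexanedioate (oxime geometry not defined) | COC(=O)CCC(=O)C(=NO)C(=O)OC(C)(C)C | intermediate (not isolated)
7 | 1-tert-butyl 6-methyl 2-amino-3-oxohexanedioate (racemic, transient) | COC(=O)CCC(=O)C(N)C(=O)OC(C)(C)C | intermediate (not isolated)
8 | tert-butyl 4-acetyl-3-(3-methoxy-3-oxopropyl)-5-methyl-1H-pyrrole-2-carboxylate | CC(=O)c1c(C)[nH]c(C(=O)OC(C)(C)C)c1CCC(=O)OC | intermediate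
9 | tert-butyl 4-(2-methoxy-2-oxoethyl)-3-(3-methoxy-3-oxopropyl)-5-methyl-1H-pyrrole-2-carboxylate | COC(=O)Cc1c(C)[nH]c(C(=O)OC(C)(C)C)c1CCC(=O)OC | intermediate
10 | tert-butyl 5-(acetoxymethyl)-4-(2-methoxy-2-oxoethyl)-3-(3-methoxy-3-oxopropyl)-1H-pyrrole-2-carboxylate | COC(=O)Cc1c(COC(C)=O)[nH]c(C(=O)OC(C)(C)C)c1CCC(=O)OC | intermediate
11 | di-tert-butyl 4-(2-methoxy-2-oxoethyl)-3-(3-methoxy-3-oxopropyl)-5-methyl-1H-pyrrole-1,2-dicarboxylate | COC(=O)Cc1c(C)n(C(=O)OC(C)(C)C)c(C(=O)OC(C)(C)C)c1CCC(=O)OC | intermediate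
12 | di-tert-butyl 5-(bromomethyl)-4-(2-methoxy-2-oxoethyl)-3-(3-methoxy-3-oxopropyl)-1H-pyrrole-1,2-dicarboxylate | COC(=O)Cc1c(CBr)n(C(=O)OC(C)(C)C)c(C(=O)OC(C)(C)C)c1CCC(=O)OC | intermediate
13 | methyl 4-oxobutanoate | COC(=O)CCC=O | starting material
14 | carbon tetrabromide | BrC(Br)(Br)Br | starting material
15 | methyl 5,5-dibromopent-4-enoate | COC(=O)CCC=C(Br)Br | intermediate
16 | {[1,5-bis(tert-butoxycarbonyl)-3-(2-methoxy-2-oxoethyl)-4-(3-methoxy-3-oxopropyl)-1H-pyrrol-2-yl]methyl}zinc bromide | COC(=O)Cc1c(C[Zn]Br)n(C(=O)OC(C)(C)C)c(C(=O)OC(C)(C)C)c1CCC(=O)OC | intermediate (not isolated)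
17 | di-tert-butyl 5-[(2Z)-2-bromo-6-methoxy-6-oxohex-2-en-1-yl]-4-(2-methoxy-2-oxoethyl)-3-(3-methoxy-3-oxopropyl)-1H-pyrrole-1,2-dicarboxylate (ring B bromoalkene) | COC(=O)CC/C=C(\Br)Cc1c(CC(=O)OC)c(CCC(=O)OC)c(C(=O)OC(C)(C)C)n1C(=O)OC(C)(C)C | intermediate
18 | methyl (4Z)-5-bromo-6-[3-(2-methoxy-2-oxoethyl)-4-(3-methoxy-3-oxopropyl)-1H-pyrrol-2-yl]hex-4-enoate (α-free ring B pyrrole) | COC(=O)CC/C=C(\Br)Cc1[nH]cc(CCC(=O)OC)c1CC(=O)OC | intermediate (not isolated)
19 | ring B–C dipyrromethane: tert-butyl 5-({5-[(2Z)-2-bromo-6-methoxy-6-oxohex-2-en-1-yl]-4-(2-methoxy-2-oxoethyl)-3-(3-methoxy-3-oxopropyl)-1H-pyrrol-2-yl}methyl)-4-(2-methoxy-2-oxoethyl)-3-(3-methoxy-3-oxopropyl)-1H-pyrrole-2-carboxylate | COC(=O)CC/C=C(\Br)Cc1[nH]c(Cc2[nH]c(C(=O)OC(C)(C)C)c(CCC(=O)OC)c2CC(=O)OC)c(CCC(=O)OC)c1CC(=O)OC | intermediate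
20 | α-free ring B–C dipyrromethane (19 with H in place of CO2t-Bu on ring C) | COC(=O)CC/C=C(\Br)Cc1[nH]c(Cc2[nH]cc(CCC(=O)OC)c2CC(=O)OC)c(CCC(=O)OC)c1CC(=O)OC | intermediate (not isolated)
21 | ring B–C–D tripyrrane tert-butyl ester (20 extended at the free α-carbon of ring C by CH2–ring D; ring D carries CO2t-Bu on its outer α-carbon; Z-bromoalkene on ring B) | COC(=O)CC/C=C(\Br)Cc1[nH]c(Cc2[nH]c(Cc3[nH]c(C(=O)OC(C)(C)C)c(CCC(=O)OC)c3CC(=O)OC)c(CCC(=O)OC)c2CC(=O)OC)c(CCC(=O)OC)c1CC(=O)OC | intermediate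
22 | α-free ring B–C–D tripyrrane (21 with H in place of CO2t-Bu on ring D) | COC(=O)CC/C=C(\Br)Cc1[nH]c(Cc2[nH]c(Cc3[nH]cc(CCC(=O)OC)c3CC(=O)OC)c(CCC(=O)OC)c2CC(=O)OC)c(CCC(=O)OC)c1CC(=O)OC | intermediate (not isolated)
23 | tri-N-Boc ring B–C–D tripyrrane (Z)-bromoalkene hexamethyl ester (22 with Boc on all three pyrrole nitrogens) | COC(=O)CC/C=C(\Br)Cc1n(C(=O)OC(C)(C)C)c(Cc2n(C(=O)OC(C)(C)C)c(Cc3n(C(=O)OC(C)(C)C)cc(CCC(=O)OC)c3CC(=O)OC)c(CCC(=O)OC)c2CC(=O)OC)c(CCC(=O)OC)c1CC(=O)OC | intermediate
24 | di-tert-butyl hydrazine-1,2-dicarboxylate | CC(C)(C)OC(=O)NNC(=O)OC(C)(C)C | starting material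
25 | di-tert-butyl 1-[(2Z)-6-methoxy-6-oxo-1-(tri-N-Boc tripyrran-yl)hex-2-en-2-yl]hydrazine-1,2-dicarboxylate (23 with N(Boc)NHBoc in place of Br, N cis to the propionate chain) | COC(=O)CC/C=C(\N(NC(=O)OC(C)(C)C)C(=O)OC(C)(C)C)Cc1n(C(=O)OC(C)(C)C)c(Cc2n(C(=O)OC(C)(C)C)c(Cc3n(C(=O)OC(C)(C)C)cc(CCC(=O)OC)c3CC(=O)OC)c(CCC(=O)OC)c2CC(=O)OC)c(CCC(=O)OC)c1CC(=O)OC | intermediate
26 | methyl iodoacetate | COC(=O)CI | starting material
27 | tert-butyldimethyl(prop-2-yn-1-yloxy)silane | C#CCO[Si](C)(C)C(C)(C)C | starting material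
28 | methyl (3E)-5-[(tert-butyldimethylsilyl)oxy]-4-iodopent-3-enoate | COC(=O)C/C=C(/I)CO[Si](C)(C)C(C)(C)C | intermediate
29 | di-tert-butyl 1-[(2E)-1-[(tert-butyldimethylsilyl)oxy]-5-methoxy-5-oxopent-2-en-2-yl]-2-[(2Z)-6-methoxy-6-oxo-1-(tri-N-Boc tripyrran-yl)hex-2-en-2-yl]hydrazine-1,2-dicarboxylate (key-step precursor) | CC(C)(C)[Si](C)(C)OC/C(=C\CC(=O)OC)N(C(=O)OC(C)(C)C)N(C(=O)OC(C)(C)C)/C(Cc1n(C(=O)OC(C)(C)C)c(Cc2n(C(=O)OC(C)(C)C)c(Cc3n(C(=O)OC(C)(C)C)cc(CCC(=O)OC)c3CC(=O)OC)c(CCC(=O)OC)c2CC(=O)OC)c(CCC(=O)OC)c1CC(=O)OC)=C\CCC(=O)OC | intermediate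
30 | acyclic bis(N-Boc imine): silyloxymethyl ketimine and tripyrranylmethyl ketimine joined through CH(CH2CO2Me)–CH(CH2CH2CO2Me) (diastereomer mixture; both sp3 centres and both C=N geometries transient and undefined) | CC(C)(C)[Si](C)(C)OCC(=NC(=O)OC(C)(C)C)C(CC(=O)OC)C(CCC(=O)OC)C(=NC(=O)OC(C)(C)C)Cc1n(C(=O)OC(C)(C)C)c(Cc2n(C(=O)OC(C)(C)C)c(Cc3n(C(=O)OC(C)(C)C)cc(CCC(=O)OC)c3CC(=O)OC)c(CCC(=O)OC)c2CC(=O)OC)c(CCC(=O)OC)c1CC(=O)OC | intermediate (not isolated)
31 | cyclic aminal: N-Boc 4,5-dihydropyrrole with C2 CH2OSi, C3 CH2CO2Me, C4 (sp3) CH2CH2CO2Me, C5 (sp3) NHBoc and tripyrranylmethyl (two transient centres, configuration undefined) | CC(C)(C)[Si](C)(C)OCC1=C(CC(=O)OC)C(CCC(=O)OC)C(NC(=O)OC(C)(C)C)(Cc2n(C(=O)OC(C)(C)C)c(Cc3n(C(=O)OC(C)(C)C)c(Cc4n(C(=O)OC(C)(C)C)cc(CCC(=O)OC)c4CC(=O)OC)c(CCC(=O)OC)c3CC(=O)OC)c(CCC(=O)OC)c2CC(=O)OC)N1C(=O)OC(C)(C)C | intermediate (not isolated)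
32 | tetra-N-Boc bilane tert-butyldimethylsilyl ether octamethyl ester (ring A: N-Boc, C2 CH2OSi, C3 CH2CO2Me, C4 CH2CH2CO2Me, C5 CH2–ring B) | CC(C)(C)[Si](C)(C)OCc1n(C(=O)OC(C)(C)C)c(Cc2n(C(=O)OC(C)(C)C)c(Cc3n(C(=O)OC(C)(C)C)c(Cc4n(C(=O)OC(C)(C)C)cc(CCC(=O)OC)c4CC(=O)OC)c(CCC(=O)OC)c3CC(=O)OC)c(CCC(=O)OC)c2CC(=O)OC)c(CCC(=O)OC)c1CC(=O)OC | intermediate
33 | tetra-N-Boc hydroxymethylbilane octamethyl ester | OCc1n(C(=O)OC(C)(C)C)c(Cc2n(C(=O)OC(C)(C)C)c(Cc3n(C(=O)OC(C)(C)C)c(Cc4n(C(=O)OC(C)(C)C)cc(CCC(=O)OC)c4CC(=O)OC)c(CCC(=O)OC)c3CC(=O)OC)c(CCC(=O)OC)c2CC(=O)OC)c(CCC(=O)OC)c1CC(=O)OC | intermediate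
34 | preuroporphyrinogen (hydroxymethylbilane) | O=C(O)CCc1c[nH]c(Cc2[nH]c(Cc3[nH]c(Cc4[nH]c(CO)c(CC(=O)O)c4CCC(=O)O)c(CC(=O)O)c3CCC(=O)O)c(CC(=O)O)c2CCC(=O)O)c1CC(=O)O | target

**Step count**

Total: 17 steps. Longest linear sequence: 14 steps (1, 2, 3, 5, 6, 8, 9, 10, 11, 12, 14, 15, 16, 17).

**Steps most likely to fail**

Step 14. The second C–N coupling must occur at an N–H flanked by a fully substituted nitrogen. While it lags, the carbonate base can shift the β,γ-double bond of 28 into conjugation with its ester, and the iodide is then lost. The fallback changes the order in which the two N–C bonds are made. It sets out from 24 and 28: the copper-catalysed N-alkenylation is run first on the unhindered hydrazide (24 in excess, short contact with base), which should give di-tert-butyl 1-[(2E)-1-[(tert-butyldimethylsilyl)oxy]-5-methoxy-5-oxopent-2-en-2-yl]hydrazine-1,2-dicarboxylate F1. F1, now the cheap partner, would be used in excess against the base-stable bromide 23 under the same type of catalysis at higher temperature, and the route is rejoined at 29.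

Step 15. After the sigmatropic shift, ring closure at a crowded, fully substituted imine carbon may be slow. Acyclic material then accumulates, and prolonged heating starts to strip Boc groups from the pyrrole nitrogens. The fallback closes ring A by Paal–Knorr condensation instead. It sets out from 29: heating is stopped once rearrangement to 30 is complete, and the two N-Boc imine groups are hydrolysed (moist silica gel or dilute aqueous citric acid in THF) to the 1,4-diketone F2. NH4OAc in MeOH at 50 °C should condense it to the ring A N–H bilane silyl ether F3. Boc2O/DMAP then restores the carbamate and the route is rejoined at 32.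

Step 6. Hydrogen abstraction from the CH2 groups of the acetate and propionate chains may compete with abstraction from the ring methyl group, giving bromide mixtures. The fallback reaches the bromide through the aldehyde. It sets out from 9: oxidation of the α-methyl group with (NH4)2Ce(NO3)6 in THF/AcOH/H2O should give the 5-formylpyrrole F4. Boc2O/DMAP would give its N-Boc derivative F5. NaBH4 in THF/MeOH at 0 °C would reduce the aldehyde to the N-Boc 5-(hydroxymethyl)pyrrole F6. An Appel reaction (14, PPh3, CH2Cl2) would convert it into 12, where the route is rejoined.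

**Further compounds**

F1 | step 14 | di-tert-butyl 1-[(2E)-1-[(tert-butyldimethylsilyl)oxy]-5-methoxy-5-oxopent-2-en-2-yl]hydrazine-1,2-dicarboxylate | CC(C)(C)[Si](C)(C)OC/C(=C\CC(=O)OC)N(NC(=O)OC(C)(C)C)C(=O)OC(C)(C)C
F2 | step 15 | 1,4-diketone: 1-silyloxy-hexane-2,5-dione with CH2CO2Me on C3, CH2CH2CO2Me on C4 and the tri-N-Boc tripyrrane on C6 (diastereomer mixture) | CC(C)(C)[Si](C)(C)OCC(=O)C(CC(=O)OC)C(CCC(=O)OC)C(=O)Cc1n(C(=O)OC(C)(C)C)c(Cc2n(C(=O)OC(C)(C)C)c(Cc3n(C(=O)OC(C)(C)C)cc(CCC(=O)OC)c3CC(=O)OC)c(CCC(=O)OC)c2CC(=O)OC)c(CCC(=O)OC)c1CC(=O)OC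
F3 | step 15 | ring A N–H bilane silyl ether octamethyl ester (Boc on rings B, C and D only) | CC(C)(C)[Si](C)(C)OCc1[nH]c(Cc2n(C(=O)OC(C)(C)C)c(Cc3n(C(=O)OC(C)(C)C)c(Cc4n(C(=O)OC(C)(C)C)cc(CCC(=O)OC)c4CC(=O)OC)c(CCC(=O)OC)c3CC(=O)OC)c(CCC(=O)OC)c2CC(=O)OC)c(CCC(=O)OC)c1CC(=O)OC
F4 | step 6 | tert-butyl 5-formyl-4-(2-methoxy-2-oxoethyl)-3-(3-methoxy-3-oxopropyl)-1H-pyrrole-2-carboxylate | COC(=O)Cc1c(C=O)[nH]c(C(=O)OC(C)(C)C)c1CCC(=O)OC
F5 | step 6 | di-tert-butyl 5-formyl-4-(2-methoxy-2-oxoethyl)-3-(3-methoxy-3-oxopropyl)-1H-pyrrole-1,2-dicarboxylate | COC(=O)Cc1c(C=O)n(C(=O)OC(C)(C)C)c(C(=O)OC(C)(C)C)c1CCC(=O)OC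
F6 | step 6 | di-tert-butyl 5-(hydroxymethyl)-4-(2-methoxy-2-oxoethyl)-3-(3-methoxy-3-oxopropyl)-1H-pyrrole-1,2-dicarboxylate | COC(=O)Cc1c(CO)n(C(=O)OC(C)(C)C)c(C(=O)OC(C)(C)C)c1CCC(=O)OC
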